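**Plan** (chain numbered C1–C9 from the enol acetate carbon, ring C1'–C6' with C1' = ring CH that carries the chain, C2'(Me)=C3', C6' = CMe2)

- Retrosynthesis: the C3 formyl group and the (E)-enol acetate are traced to the two arms (epoxide CH2 and CH2OH) of an (R)-2,2-disubstituted epoxy alcohol; cutting C4–C5 then leaves (S)-α-monocyclofarnesyl bromide and the dianion of 2-methylprop-2-en-1-ol.
- The ring is cut across C1'–C6' and C4'–C5': the C2'=C3' double bond lies opposite these two bonds, so the cyclohexene is the [4+2] adduct of an (E)-1-alkyl-2-methylbuta-1,3-diene (C1'–C4') and a 1,1-disubstituted alkene (C5'=C6').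
- 2-Methylacrolein stands in for isobutene: its formyl group activates the dienophile and is afterwards reduced to the second C6' methyl. The diene comes from geranyl acetate, which already holds the (6E)-alkene.
- Forward: geranyl acetate → terminal diene → ring by enantioselective cycloaddition → CHO to CH3 → allylic bromide → C4–C5 bond → epoxidation → arm-by-arm elaboration at C3.
- Stereochemistry: C1' (S) from the chiral boron Lewis acid in the cycloaddition (enal face plus endo mode); C3 (R) from Sharpless epoxidation with D-(−)-tartrate; C6=C7 (E) from geraniol; C1=C2 (E) from a boron-Wittig olefination and a stereoretentive boron-to-acetate exchange.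

Key step: step 3

Assumption 1: the (S)-configured oxazaborolidinium salt is taken to shield the same face of bound 2-methylacrolein as this catalyst class does with simple dienes, which with an endo formyl group leads to (1S,2R)-6; should the adduct prove to be the mirror image, the (R)-configured catalyst is used with no other change.

Assumption 2: geranyl acetate is used as the pure (2E) isomer; 1, 5, 10 and all reagents are commercial.

**Step 1**
Reactants: 1 geranyl acetate
Product: 3 (2E,6E)-3,7-dimethyl-8-oxoocta-2,6-dien-1-yl acetate, via allylic alcohol 2 (not isolated)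
Conditions: SeO2 (cat.), t-BuOOH, salicylic acid (cat.), CH2Cl2, rt; filter, concentrate; then MnO2, CH2Cl2, rt
Reagents that add atoms: selenium dioxide (O=[Se]=O, oxygen carrier) and tert-butyl hydroperoxide (CC(C)(C)OO)
Why: Allylic oxidation by SeO2 (ene reaction, then [2,3]-sigmatropic shift) attacks the (E)-methyl group of the terminal trisubstituted alkene selectively, and MnO2 then oxidises the allylic alcohol to the (E)-enal without touching the allylic acetate.

**Step 2**
Reactants: 3 (2E,6E)-3,7-dimethyl-8-oxoocta-2,6-dien-1-yl acetate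
Product: 4 (2E,6E)-3,7-dimethylnona-2,6,8-trien-1-yl acetate
Conditions: Ph3PCH3Br, KN(SiMe3)2, THF, 0 °C; then 3, −78 → 0 °C
Reagents that add atoms: methyltriphenylphosphonium bromide (C[P+](c1ccccc1)(c1ccccc1)c1ccccc1.[Br-])
Why: Wittig methylenation of the aldehyde by the non-stabilised ylide at low temperature is far faster than attack on the acetate and leaves the (E)-trisubstituted alkene unchanged, giving the (E)-1-alkyl-2-methyl diene.

**Step 3**
Reactants: 4 (2E,6E)-3,7-dimethylnona-2,6,8-trien-1-yl acetate; 5 2-methylprop-2-enal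
Product: 6 (1S,2R)-2-[(3E)-5-acetoxy-3-methylpent-3-en-1-yl]-1,3-dimethylcyclohex-3-ene-1-carbaldehyde
Conditions: (S)-3,3-diphenyl-1-(2-methylphenyl)tetrahydro-1H,3H-pyrrolo[1,2-c][1,3,2]oxazaborole (20 mol %), HN(SO2CF3)2 (17 mol %), CH2Cl2, −78 °C
Reagents that add atoms: none
Why: A concerted but asynchronous normal-demand [4+2] cycloaddition (closest known type: enantioselective Diels–Alder reaction of 2-substituted acroleins with acyclic dienes under chiral cationic boron Lewis acids) in which the boron-bound s-trans enal adds across the s-cis diene and forms C4'–C5' and C1'–C6' at once. The cyclohexene ring closes in the intermolecular [4+2] mode (two σ bonds from one diene and one dienophile, no tether), and the (E)-diene keeps the chain in the outside position so that the s-cis conformer is accessible. The quaternary C6' is set by the enal face left open by the catalyst's aryl group that lies under the coordinated enal (a formyl C–H···O contact fixes its conformation), and C1' follows from it through the endo position of the Lewis-acid-bound formyl group, which places CHO cis to the chain; together they should give (1S,2R)-6, whose C6' centre is erased in step 4 so that only the ring CH remains. The selectivity the step needs is regioselectivity: the leading bond should join the unsubstituted β-carbon of the enal to the unsubstituted diene terminus, with the developing allyl cation stabilised at the alkyl-bearing terminus, so that the quaternary carbon ends next to the chain, the 1-alkyl group and the lower hindrance outweighing the opposing 2-methyl group. Chemoselectivity rests on the conjugated diene being the only 4π unit and on the isolated trisubstituted alkene and the allylic acetate being inert at −78 °C.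

**Step 4**
Reactants: 6 (1S,2R)-2-[(3E)-5-acetoxy-3-methylpent-3-en-1-yl]-1,3-dimethylcyclohex-3-ene-1-carbaldehyde
Product: 8 (2E)-3-methyl-5-[(1S)-2,6,6-trimethylcyclohex-2-en-1-yl]pent-2-en-1-ol, via hydroxy hydrazone 7 (not isolated)
Conditions: N2H4·H2O, KOH, diethylene glycol, 130 °C, then 200 °C with removal of water, under N2
Reagents that add atoms: none
Why: Wolff–Kishner reduction (Huang–Minlon procedure) converts the non-enolisable neopentyl aldehyde into the second C6' methyl group through its hydrazone, removing the activating group and the C6' stereocentre, while the hot KOH also cleaves the acetate; the ring CH is not acidic and keeps its configuration.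

**Step 5**
Reactants: 8 (2E)-3-methyl-5-[(1S)-2,6,6-trimethylcyclohex-2-en-1-yl]pent-2-en-1-ol
Product: 9 (6S)-6-[(3E)-5-bromo-3-methylpent-3-en-1-yl]-1,5,5-trimethylcyclohex-1-ene
Conditions: PBr3, pyridine (cat.), Et2O, −10 °C
Reagents that add atoms: phosphorus tribromide (BrP(Br)Br)
Why: Bromination of a primary allylic alcohol with PBr3 (SN2 on the bromophosphite) under weakly basic conditions should avoid allylic transposition and acid-induced cyclisation of the 1,5-diene.

**Step 6**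
Reactants: 9 (6S)-6-[(3E)-5-bromo-3-methylpent-3-en-1-yl]-1,5,5-trimethylcyclohex-1-ene; 10 2-methylprop-2-en-1-ol
Product: 11 (5E)-6-methyl-2-methylidene-8-[(1S)-2,6,6-trimethylcyclohex-2-en-1-yl]oct-5-en-1-ol
Conditions: 10, n-BuLi (2.1 equiv), TMEDA, Et2O–hexane, 0 °C → rt; then 9, −78 °C → rt
Reagents that add atoms: none
Why: C-Alkylation of the allylic dianion of methallyl alcohol (alkoxide-directed allylic lithiation) by the primary allylic bromide in the SN2 sense forms C4–C5 and delivers the 2-substituted allylic alcohol directly.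

**Step 7**
Reactants: 11 (5E)-6-methyl-2-methylidene-8-[(1S)-2,6,6-trimethylcyclohex-2-en-1-yl]oct-5-en-1-ol
Product: 12 [(2R)-2-{(3E)-4-methyl-6-[(1S)-2,6,6-trimethylcyclohex-2-en-1-yl]hex-3-en-1-yl}oxiran-2-yl]methanol
Conditions: Ti(OiPr)4 (10 mol %), D-(−)-diisopropyl tartrate (12 mol %), t-BuOOH, 4 Å molecular sieves, CH2Cl2, −20 °C; non-basic work-up
Reagents that add atoms: tert-butyl hydroperoxide (CC(C)(C)OO)
Why: Sharpless asymmetric epoxidation acts only on the allylic-alcohol alkene, and with D-(−)-tartrate the oxygen is delivered to the face that gives the (R)-epoxy alcohol, so C3 is set by the catalyst; the non-basic work-up avoids Payne interchange of the two arms.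

**Step 8**
Reactants: 12 [(2R)-2-{(3E)-4-methyl-6-[(1S)-2,6,6-trimethylcyclohex-2-en-1-yl]hex-3-en-1-yl}oxiran-2-yl]methanol
Product: 13 (2S)-2-{(3E)-4-methyl-6-[(1S)-2,6,6-trimethylcyclohex-2-en-1-yl]hex-3-en-1-yl}oxirane-2-carbaldehyde
Conditions: Dess–Martin periodinane, NaHCO3, CH2Cl2, 0 °C → rt
Reagents that add atoms: none
Why: Dess–Martin oxidation of the primary alcohol under buffered conditions gives the non-enolisable epoxy aldehyde without forming an alkoxide, so the configuration at C3 is not scrambled (the descriptor changes only by priority).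

**Step 9**
Reactants: 13 (2S)-2-{(3E)-4-methyl-6-[(1S)-2,6,6-trimethylcyclohex-2-en-1-yl]hex-3-en-1-yl}oxirane-2-carbaldehyde
Product: 14 4,4,5,5-tetramethyl-2-[(E)-2-((2R)-2-{(3E)-4-methyl-6-[(1S)-2,6,6-trimethylcyclohex-2-en-1-yl]hex-3-en-1-yl}oxiran-2-yl)ethenyl]-1,3,2-dioxaborolane
Conditions: CH2(Bpin)2, lithium 2,2,6,6-tetramethylpiperidide (LiTMP), THF, 0 °C; then 13, −78 °C → rt
Reagents that add atoms: bis(4,4,5,5-tetramethyl-1,3,2-dioxaborolan-2-yl)methane (CC1(C)OB(CB2OC(C)(C)C(C)(C)O2)OC1(C)C)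
Why: Boron-Wittig olefination: the α-boryl carbanion adds to the aldehyde far faster than to the epoxide at −78 °C and syn-elimination of the boron alkoxide should give the (E)-alkenyl boronate.

**Step 10**
Reactants: 14 4,4,5,5-tetramethyl-2-[(E)-2-((2R)-2-{(3E)-4-methyl-6-[(1S)-2,6,6-trimethylcyclohex-2-en-1-yl]hex-3-en-1-yl}oxiran-2-yl)ethenyl]-1,3,2-dioxaborolane
Product: 16 (1E,3R,6E)-3-{[(4-methoxybenzyl)oxy]methyl}-7-methyl-1-(4,4,5,5-tetramethyl-1,3,2-dioxaborolan-2-yl)-9-[(1S)-2,6,6-trimethylcyclohex-2-en-1-yl]nona-1,6-dien-3-yl acetate, via sodium alkoxide 15 (not isolated)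
Conditions: 4-MeOC6H4CH2OH, NaH, DMF, 0 → 50 °C; then Ac2O, 0 °C → rt
Reagents that add atoms: 4-methoxybenzyl alcohol (COc1ccc(CO)cc1); acetic anhydride (CC(=O)OC(C)=O)
Why: SN2 opening of the 2,2-disubstituted epoxide by 4-methoxybenzyl oxide at the unhindered CH2 leaves the C3–O bond untouched (configuration retained), and trapping the tertiary sodium alkoxide with acetic anhydride installs the tertiary acetate in the same operation.

**Step 11**
Reactants: 16 (1E,3R,6E)-3-{[(4-methoxybenzyl)oxy]methyl}-7-methyl-1-(4,4,5,5-tetramethyl-1,3,2-dioxaborolan-2-yl)-9-[(1S)-2,6,6-trimethylcyclohex-2-en-1-yl]nona-1,6-dien-3-yl acetate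
Product: 17 potassium [(1E,3R,6E)-3-acetoxy-3-{[(4-methoxybenzyl)oxy]methyl}-7-methyl-9-[(1S)-2,6,6-trimethylcyclohex-2-en-1-yl]nona-1,6-dien-1-yl]trifluoroborate
Conditions: KHF2 (aq.), MeOH, rt; pinacol removed by co-evaporation
Reagents that add atoms: potassium hydrogen difluoride ([K+].[F-].F)
Why: Ligand exchange of the pinacol ester with KHF2 gives the alkenyltrifluoroborate with retention of alkene geometry, the form required for the copper coupling.

**Step 12**
Reactants: 17 potassium [(1E,3R,6E)-3-acetoxy-3-{[(4-methoxybenzyl)oxy]methyl}-7-methyl-9-[(1S)-2,6,6-trimethylcyclohex-2-en-1-yl]nona-1,6-dien-1-yl]trifluoroborate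
Product: 18 (1E,3R,6E)-3-{[(4-methoxybenzyl)oxy]methyl}-7-methyl-9-[(1S)-2,6,6-trimethylcyclohex-2-en-1-yl]nona-1,6-diene-1,3-diyl diacetate
Conditions: AcOH, CuBr (10 mol %), DMAP (20 mol %), 4 Å molecular sieves, O2 (1 atm), CH2Cl2, 40 °C
Reagents that add atoms: acetic acid (CC(=O)O)
Why: Copper-catalysed oxidative C–O coupling of an alkenyltrifluoroborate with a carboxylic acid (Chan–Lam-type: transmetalation, oxidation by O2 to trivalent copper, reductive elimination) replaces boron by acetate with retention, giving the (E)-enol acetate without any enolate that could expel the β-acetoxy group.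

**Step 13**
Reactants: 18 (1E,3R,6E)-3-{[(4-methoxybenzyl)oxy]methyl}-7-methyl-9-[(1S)-2,6,6-trimethylcyclohex-2-en-1-yl]nona-1,6-diene-1,3-diyl diacetate
Product: 19 (1E,3R,6E)-3-(hydroxymethyl)-7-methyl-9-[(1S)-2,6,6-trimethylcyclohex-2-en-1-yl]nona-1,6-diene-1,3-diyl diacetate
Conditions: DDQ, CH2Cl2–pH 7 buffer, 0 °C; used at once
Reagents that add atoms: none
Why: Oxidative cleavage of the 4-methoxybenzyl ether by DDQ under neutral conditions frees the primary alcohol without acid or base, so the enol acetate survives and the tertiary acetate has little occasion to migrate.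

**Step 14**
Reactants: 19 (1E,3R,6E)-3-(hydroxymethyl)-7-methyl-9-[(1S)-2,6,6-trimethylcyclohex-2-en-1-yl]nona-1,6-diene-1,3-diyl diacetate
Product: 20 (1E,3R,6E)-3-formyl-7-methyl-9-[(1S)-2,6,6-trimethylcyclohex-2-en-1-yl]nona-1,6-diene-1,3-diyl diacetate
Conditions: Dess–Martin periodinane, NaHCO3, CH2Cl2, 0 °C → rt
Reagents that add atoms: none
Why: Dess–Martin oxidation of the neopentyl primary alcohol under buffered conditions gives the non-enolisable α-acetoxy aldehyde; no stereocentre is touched.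

**Compound list**

1 | geranyl acetate, (2E)-3,7-dimethylocta-2,6-dien-1-yl acetate | CC(=O)OC/C=C(\C)CCC=C(C)C | starting material
2 | (2E,6E)-8-hydroxy-3,7-dimethylocta-2,6-dien-1-yl acetate | CC(=O)OC/C=C(\C)CC/C=C(\C)CO | intermediate (not isolated)
3 | (2E,6E)-3,7-dimethyl-8-oxoocta-2,6-dien-1-yl acetate | CC(=O)OC/C=C(\C)CC/C=C(\C)C=O | intermediate
4 | (2E,6E)-3,7-dimethylnona-2,6,8-trien-1-yl acetate | CC(=O)OC/C=C(\C)CC/C=C(\C)C=C | intermediate
5 | 2-methylprop-2-enal (2-methylacrolein) | CC(=C)C=O | starting material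
6 | (1S,2R)-2-[(3E)-5-acetoxy-3-methylpent-3-en-1-yl]-1,3-dimethylcyclohex-3-ene-1-carbaldehyde | CC(=O)OC/C=C(\C)CC[C@@H]1C(C)=CCC[C@]1(C)C=O | intermediate
7 | (E)-hydrazone of (1S,2R)-2-[(3E)-5-hydroxy-3-methylpent-3-en-1-yl]-1,3-dimethylcyclohex-3-ene-1-carbaldehyde | OC/C=C(\C)CC[C@@H]1C(C)=CCC[C@]1(C)/C=N/N | intermediate (not isolated)
8 | (2E)-3-methyl-5-[(1S)-2,6,6-trimethylcyclohex-2-en-1-yl]pent-2-en-1-ol ((S)-α-monocyclofarnesol) | OC/C=C(\C)CC[C@@H]1C(C)=CCCC1(C)C | intermediate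
9 | (6S)-6-[(3E)-5-bromo-3-methylpent-3-en-1-yl]-1,5,5-trimethylcyclohex-1-ene | BrC/C=C(\C)CC[C@@H]1C(C)=CCCC1(C)C | intermediate
10 | 2-methylprop-2-en-1-ol | CC(=C)CO | starting material
11 | (5E)-6-methyl-2-methylidene-8-[(1S)-2,6,6-trimethylcyclohex-2-en-1-yl]oct-5-en-1-ol | C=C(CO)CC/C=C(\C)CC[C@@H]1C(C)=CCCC1(C)C | intermediate
12 | [(2R)-2-{(3E)-4-methyl-6-[(1S)-2,6,6-trimethylcyclohex-2-en-1-yl]hex-3-en-1-yl}oxiran-2-yl]methanol | OC[C@@]1(CO1)CC/C=C(\C)CC[C@@H]2C(C)=CCCC2(C)C | intermediate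
13 | (2S)-2-{(3E)-4-methyl-6-[(1S)-2,6,6-trimethylcyclohex-2-en-1-yl]hex-3-en-1-yl}oxirane-2-carbaldehyde | O=C[C@@]1(CO1)CC/C=C(\C)CC[C@@H]2C(C)=CCCC2(C)C | intermediate
14 | 4,4,5,5-tetramethyl-2-[(E)-2-((2R)-2-{(3E)-4-methyl-6-[(1S)-2,6,6-trimethylcyclohex-2-en-1-yl]hex-3-en-1-yl}oxiran-2-yl)ethenyl]-1,3,2-dioxaborolane | CC1(C)OB(OC1(C)C)/C=C/[C@@]2(CO2)CC/C=C(\C)CC[C@@H]3C(C)=CCCC3(C)C | intermediate
15 | sodium (1E,3R,6E)-3-{[(4-methoxybenzyl)oxy]methyl}-7-methyl-1-(4,4,5,5-tetramethyl-1,3,2-dioxaborolan-2-yl)-9-[(1S)-2,6,6-trimethylcyclohex-2-en-1-yl]nona-1,6-dien-3-olate | CC1(C)OB(OC1(C)C)/C=C/[C@@](COCc2ccc(OC)cc2)(CC/C=C(\C)CC[C@@H]3C(C)=CCCC3(C)C)[O-].[Na+] | intermediate (not isolated)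
16 | (1E,3R,6E)-3-{[(4-methoxybenzyl)oxy]methyl}-7-methyl-1-(4,4,5,5-tetramethyl-1,3,2-dioxaborolan-2-yl)-9-[(1S)-2,6,6-trimethylcyclohex-2-en-1-yl]nona-1,6-dien-3-yl acetate | CC1(C)OB(OC1(C)C)/C=C/[C@@](COCc2ccc(OC)cc2)(CC/C=C(\C)CC[C@@H]3C(C)=CCCC3(C)C)OC(C)=O | intermediate
17 | potassium [(1E,3R,6E)-3-acetoxy-3-{[(4-methoxybenzyl)oxy]methyl}-7-methyl-9-[(1S)-2,6,6-trimethylcyclohex-2-en-1-yl]nona-1,6-dien-1-yl]trifluoroborate | [K+].F[B-](F)(F)/C=C/[C@@](COCc1ccc(OC)cc1)(CC/C=C(\C)CC[C@@H]2C(C)=CCCC2(C)C)OC(C)=O | intermediate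
18 | (1E,3R,6E)-3-{[(4-methoxybenzyl)oxy]methyl}-7-methyl-9-[(1S)-2,6,6-trimethylcyclohex-2-en-1-yl]nona-1,6-diene-1,3-diyl diacetate | CC(=O)O/C=C/[C@@](COCc1ccc(OC)cc1)(CC/C=C(\C)CC[C@@H]2C(C)=CCCC2(C)C)OC(C)=O | intermediate
19 | (1E,3R,6E)-3-(hydroxymethyl)-7-methyl-9-[(1S)-2,6,6-trimethylcyclohex-2-en-1-yl]nona-1,6-diene-1,3-diyl diacetate | CC(=O)O/C=C/[C@@](CO)(CC/C=C(\C)CC[C@@H]1C(C)=CCCC1(C)C)OC(C)=O | intermediate
20 | (1E,3R,6E)-3-formyl-7-methyl-9-[(1S)-2,6,6-trimethylcyclohex-2-en-1-yl]nona-1,6-diene-1,3-diyl diacetate | CC(=O)O/C=C/[C@@](C=O)(CC/C=C(\C)CC[C@@H]1C(C)=CCCC1(C)C)OC(C)=O | target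

**Step count**

Total step count: 14. Longest linear sequence: 14 steps (1 → 20); 5 and 10 enter as single building blocks.

**Steps most likely to fail**

Step 3 (key step). The dienophile may add in the reversed orientation, because the methyl group on the internal diene carbon opposes the directing effect of the 1-alkyl group. An incomplete endo or facial preference would also lower the enantiomeric purity at C1'. The fallback enforces the orientation with a removable oxygen on the internal diene carbon next to the CH2 terminus, so that both donors direct alike; it sets out from 3 and comes back at 8.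
- MeMgBr (1 equiv, THF, −78 °C) adds to the aldehyde of 3 to give (2E,6E)-8-hydroxy-3,7-dimethylnona-2,6-dien-1-yl acetate F1.
- MnO2 gives the enone (2E,6E)-3,7-dimethyl-8-oxonona-2,6-dien-1-yl acetate F2.
- i-Pr3SiOSO2CF3/Et3N gives (2E,6E)-3,7-dimethyl-8-[(triisopropylsilyl)oxy]nona-2,6,8-trien-1-yl acetate F3.
- Cycloaddition of F3 with 5 under the catalyst of step 3 should give (1S,2R)-2-[(3E)-5-acetoxy-3-methylpent-3-en-1-yl]-1,3-dimethyl-4-[(triisopropylsilyl)oxy]cyclohex-3-ene-1-carbaldehyde F4.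
- CsF and PhN(SO2CF3)2 convert the silyl enol ether regiospecifically into (1S,2R)-2-[(3E)-5-acetoxy-3-methylpent-3-en-1-yl]-1,3-dimethyl-4-{[(trifluoromethyl)sulfonyl]oxy}cyclohex-3-ene-1-carbaldehyde F5.
- The acetate is removed first (K2CO3, MeOH, 0 °C), because zerovalent palladium would ionise it, to give (1S,2R)-2-[(3E)-5-hydroxy-3-methylpent-3-en-1-yl]-1,3-dimethyl-4-{[(trifluoromethyl)sulfonyl]oxy}cyclohex-3-ene-1-carbaldehyde F6.
- Pd(OAc)2/PPh3 with Bu3N–HCO2H reduces the enol triflate to (1S,2R)-2-[(3E)-5-hydroxy-3-methylpent-3-en-1-yl]-1,3-dimethylcyclohex-3-ene-1-carbaldehyde F7.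
- The conditions of step 4 then convert F7 into 8.

Step 6. The strongly basic dianion may attack the allylic bromide in the SN2' sense, be alkylated on oxygen, or cause elimination, so that little C4–C5 coupling results. The fallback reverses the polarity (sulfone-stabilised carbanion at C5, electrophilic C4 unit); it sets out from 9 and comes back at 11.
- PhSO2Na (DMF, rt) gives {[(2E)-3-methyl-5-[(1S)-2,6,6-trimethylcyclohex-2-en-1-yl]pent-2-en-1-yl]sulfonyl}benzene F8.
- n-BuLi (THF, −78 °C) and ethyl 2-(bromomethyl)acrylate give, by addition–elimination, ethyl (5E)-6-methyl-2-methylidene-4-(phenylsulfonyl)-8-[(1S)-2,6,6-trimethylcyclohex-2-en-1-yl]oct-5-enoate F9 (epimers at the sulfonyl carbon, of no consequence).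
- i-Bu2AlH (CH2Cl2, −78 °C) reduces the ester to (5E)-6-methyl-2-methylidene-4-(phenylsulfonyl)-8-[(1S)-2,6,6-trimethylcyclohex-2-en-1-yl]oct-5-en-1-ol F10.
- PdCl2(dppp)/LiBHEt3 (THF, 0 °C) removes the allylic sulfonyl group, with hydride delivered to the less hindered allyl terminus, and gives 11.

Step 10. The tertiary alkoxide may be acetylated incompletely in the one-pot procedure, and the alkenyl boronate may be degraded by the hot alkoxide. The fallback introduces boron only after the basic step and runs the acylation separately; it sets out from 13 and comes back at 16.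
- Seyferth–Gilbert homologation with the Ohira–Bestmann reagent (K2CO3, MeOH) gives (2R)-2-ethynyl-2-{(3E)-4-methyl-6-[(1S)-2,6,6-trimethylcyclohex-2-en-1-yl]hex-3-en-1-yl}oxirane F11.
- 4-MeOC6H4CH2OH/NaH (DMF, 50 °C) with aqueous work-up gives (3R,6E)-3-{[(4-methoxybenzyl)oxy]methyl}-7-methyl-9-[(1S)-2,6,6-trimethylcyclohex-2-en-1-yl]non-6-en-1-yn-3-ol F12.
- Ac2O, DMAP and Et3N (40 °C) give (3R,6E)-3-{[(4-methoxybenzyl)oxy]methyl}-7-methyl-9-[(1S)-2,6,6-trimethylcyclohex-2-en-1-yl]non-6-en-1-yn-3-yl acetate F13.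
- Hydroboration with pinacolborane and Cp2Zr(H)Cl (cat.) gives 16.

**Further compounds**

F1 | step 3 | (2E,6E)-8-hydroxy-3,7-dimethylnona-2,6-dien-1-yl acetate | CC(=O)OC/C=C(\C)CC/C=C(\C)C(C)O
F2 | step 3 | (2E,6E)-3,7-dimethyl-8-oxonona-2,6-dien-1-yl acetate | CC(=O)OC/C=C(\C)CC/C=C(\C)C(C)=O
F3 | step 3 | (2E,6E)-3,7-dimethyl-8-[(triisopropylsilyl)oxy]nona-2,6,8-trien-1-yl acetate | CC(=O)OC/C=C(\C)CC/C=C(\C)C(=C)O[Si](C(C)C)(C(C)C)C(C)C
F4 | step 3 | (1S,2R)-2-[(3E)-5-acetoxy-3-methylpent-3-en-1-yl]-1,3-dimethyl-4-[(triisopropylsilyl)oxy]cyclohex-3-ene-1-carbaldehyde | CC(=O)OC/C=C(\C)CC[C@@H]1C(C)=C(O[Si](C(C)C)(C(C)C)C(C)C)CC[C@]1(C)C=O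
F5 | step 3 | (1S,2R)-2-[(3E)-5-acetoxy-3-methylpent-3-en-1-yl]-1,3-dimethyl-4-{[(trifluoromethyl)sulfonyl]oxy}cyclohex-3-ene-1-carbaldehyde | CC(=O)OC/C=C(\C)CC[C@@H]1C(C)=C(OS(=O)(=O)C(F)(F)F)CC[C@]1(C)C=O
F6 | step 3 | (1S,2R)-2-[(3E)-5-hydroxy-3-methylpent-3-en-1-yl]-1,3-dimethyl-4-{[(trifluoromethyl)sulfonyl]oxy}cyclohex-3-ene-1-carbaldehyde | OC/C=C(\C)CC[C@@H]1C(C)=C(OS(=O)(=O)C(F)(F)F)CC[C@]1(C)C=O
F7 | step 3 | (1S,2R)-2-[(3E)-5-hydroxy-3-methylpent-3-en-1-yl]-1,3-dimethylcyclohex-3-ene-1-carbaldehyde | OC/C=C(\C)CC[C@@H]1C(C)=CCC[C@]1(C)C=O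
F8 | step 6 | {[(2E)-3-methyl-5-[(1S)-2,6,6-trimethylcyclohex-2-en-1-yl]pent-2-en-1-yl]sulfonyl}benzene | O=S(=O)(C/C=C(\C)CC[C@@H]1C(C)=CCCC1(C)C)c1ccccc1
F9 | step 6 | ethyl (5E)-6-methyl-2-methylidene-4-(phenylsulfonyl)-8-[(1S)-2,6,6-trimethylcyclohex-2-en-1-yl]oct-5-enoate | CCOC(=O)C(=C)CC(/C=C(\C)CC[C@@H]1C(C)=CCCC1(C)C)S(=O)(=O)c1ccccc1
F10 | step 6 | (5E)-6-methyl-2-methylidene-4-(phenylsulfonyl)-8-[(1S)-2,6,6-trimethylcyclohex-2-en-1-yl]oct-5-en-1-ol | OCC(=C)CC(/C=C(\C)CC[C@@H]1C(C)=CCCC1(C)C)S(=O)(=O)c1ccccc1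
F11 | step 10 | (2R)-2-ethynyl-2-{(3E)-4-methyl-6-[(1S)-2,6,6-trimethylcyclohex-2-en-1-yl]hex-3-en-1-yl}oxirane | C#C[C@@]1(CO1)CC/C=C(\C)CC[C@@H]2C(C)=CCCC2(C)C
F12 | step 10 | (3R,6E)-3-{[(4-methoxybenzyl)oxy]methyl}-7-methyl-9-[(1S)-2,6,6-trimethylcyclohex-2-en-1-yl]non-6-en-1-yn-3-ol | C#C[C@@](COCc1ccc(OC)cc1)(CC/C=C(\C)CC[C@@H]2C(C)=CCCC2(C)C)O
F13 | step 10 | (3R,6E)-3-{[(4-methoxybenzyl)oxy]methyl}-7-methyl-9-[(1S)-2,6,6-trimethylcyclohex-2-en-1-yl]non-6-en-1-yn-3-yl acetate | C#C[C@@](COCc1ccc(OC)cc1)(CC/C=C(\C)CC[C@@H]2C(C)=CCCC2(C)C)OC(C)=O
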